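Each electrophile that the nucleophile turns into target sets one acid free, and that acid has two takers, the nucleophile and the free base.

    protic impurity + free base → quenched reagent (k1 = 2.5 M⁻¹ s⁻¹)
    nucleophile + acid set free ⇌ protonated nucleophile, settled at all times (K2 = 2.7 × 10⁵ M⁻¹)
    electrophile + target → side product (k3 = 4.9 M⁻¹ s⁻¹)
    target ⇌ isomer of the product (K4 = 2.8, k4 = 0.0028 s⁻¹)
    electrophile + nucleophile → acid set free + target (k5 = 4.1 M⁻¹ s⁻¹)
    acid set free + free base ⇌ salt of the base, settled at all times (K6 = 9.6 × 10⁵ M⁻¹)

| setting | Saturday's | Thursday's | Friday's |
|---|---|---|---|
| electrophile | 5.0 mM | 5.0 mM | 5.0 mM |
| nucleophile | 1.05 equiv | 1.05 equiv | 1.05 equiv |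
| free base | 3.00 equiv | 4.50 equiv | 6.80 equiv |
| protic impurity | 2.50 mM | 2.50 mM | 2.50 mM |
| time | 4.0 min | 4.0 min | 4.0 min |

- percent here means electrophile units held: one side product counts as two
- run time (Saturday's): 4.0 min

1. part of the electrophile that has reacted at the end, Saturday's
2. part of the electrophile that has reacted at the end, Thursday's
3. part of the electrophile that has reacted at the end, Friday's
4. what raising the equivalents of free base from its lowest to its highest value here does to the part of the electrophile that has reacted (changes below 5 percentage points count as none) (no change / it rises / it falls)

*Both acid steps are fast. What do you write down first?*

Both balances hold the same free acid, so it cancels between them. Saturday's charges give 10.2 for what I call the split: salt of the base per protonated nucleophile, which is the base's balance constant times free base over the nucleophile's balance constant times nucleophile. In Saturday's flask the base therefore takes more acid than the nucleophile.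

*But the impurity eats base. Does your number survive?*

Not quite. Let the impurity take its 2.50 mM of base, and Saturday's split drops to 8.47. After that, each target made removes one nucleophile and one base. Since Saturday's flask then holds more base than nucleophile, equal subtraction raises the split from there.

*So how much nucleophile is lost to acid?*

Take the whole electrophile charge as acid, a harsh case. On that count Saturday's flask ties up 0.528 mM of nucleophile. Friday's split after the impurity is 21.3, which ties up 0.224 mM. On that same count the two flasks differ by 5.80% of the nucleophile charge.

*And what does that do to the answer?*

I treat the electrophile's loss as pseudo-first-order. Taking that shift as a fractional change in rate, this estimate moves the reacted part by at most exp(-1) of it, here 2.1 percentage points, less than the 5 points that counts. I commit to no change with base. The level itself needs stepping, and I did not do that.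

The forecast did, and gives 97.6%, 97.8% and 97.9% for Saturday's, Thursday's and Friday's, with the trend as no change: “The effect of base is negligible”.

The flasks give 97.7%, 97.8% and 97.9%, so the trend is no change, with a change of 0.21 points.

Saturday's split, 10.2 from the charges, stands at 19.3 from the free amounts at the end, with 3.20 mM of salt of the base against 0.166 mM of protonated nucleophile. Friday's split at the end, 55.8, goes with 0.0598 mM of protonated nucleophile, and free nucleophile stands at 34% of its charge against Saturday's 33%.

The numbers were drawn at random within sensible limits; the flask was simulated.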